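Assumption: the SMILES has no stereodescriptor, no stereocentre and no configurationally stable axis. The target is treated as achiral, so "single enantiomer" needs no action.

**Retrosynthetic overview**
- Ring A is bought as 2-amino-3-bromophenol (1) and converted into its o-quinone diazide (2). Ring B is bought as 2,4-dibromophenol (3). No ring is formed.
- Key disconnection: the C2–OAr bond. It is made by Rh(II)-carbenoid O–H insertion of 2 into 3, not by Ullmann, SNAr or iodonium O-arylation. Rearomatisation gives free phenol 4 directly, with no protecting group, and the former C–N carbon fixes the regiochemistry.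
- Last disconnection: C4–Br and C6–Br, by OH-directed double bromination of 4 (through 5) to target 6.

**Step 1**
Reactants: 1 2-amino-3-bromophenol
Product: 2 5-bromo-6-diazocyclohexa-2,4-dien-1-one
Conditions: t-BuONO (1.3 equiv), AcOH (0.2 equiv), CH2Cl2/THF 4:1, 0 °C, dark, 1 added slowly to the nitrite; cold aq NaHCO3 wash, dry, concentrate below 25 °C
Reagents that add atoms: tert-butyl nitrite, CC(C)(C)ON=O
Why: Aprotic diazotisation of a primary arylamine, in which the ortho-OH loses its proton as the diazonium forms, gives the neutral o-quinone diazide directly; Ar–Br is inert and no stereocentre is formed.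

**Step 2**
Reactants: 2 5-bromo-6-diazocyclohexa-2,4-dien-1-one, 3 2,4-dibromophenol
Product: 4 3-bromo-2-(2,4-dibromophenoxy)phenol
Conditions: Rh2(OAc)4 (2 mol %), 3 (4 equiv), 4 Å MS, ClCH2CH2Cl, 65 °C, dark, 2 added by syringe pump over 4 h
Reagents that add atoms: none
Why: Proposed new method: Rh(II) expels N2 from the o-quinone diazide to give an electrophilic quinoid α-oxo carbenoid, the oxygen of 3 (para position blocked, ring deactivated toward C-arylation) attacks the carbene carbon to form an oxonium ylide, and proton transfer to the carbonyl oxygen rearomatises ring A so the aryloxy group sits on the former C–N carbon between OH and Br; the closest known reaction type is Rh2(OAc)4-catalysed O–H insertion of α-diazoketones and 1,2-diazonaphthoquinones into alcohols and phenols, metal catalysis well below the thermal decomposition range in the dark suppresses Wolff ring contraction, Rh(II) does not insert into Ar–Br, and no stereocentre is formed.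

**Step 3**
Reactants: 4 3-bromo-2-(2,4-dibromophenoxy)phenol
Product: 6 3,4,6-tribromo-2-(2,4-dibromophenoxy)phenol, via para-monobromide 5 (not isolated)
Conditions: Br2 (2.05 equiv), AcOH, 15 → 25 °C
Reagents that add atoms: bromine, BrBr
Why: In this electrophilic aromatic bromination (SEAr) the free OH is the dominant donor and directs to its only open para (C4) and ortho (C6) sites, which are also ortho/para to C3–Br, while C5 is meta to OH and ring B is deactivated by two bromines, so either order of attack converges on 6; no stereocentre is formed.

**Compound list**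
1 | 2-amino-3-bromophenol | Nc1c(O)cccc1Br | starting material
2 | 5-bromo-6-diazocyclohexa-2,4-dien-1-one (o-quinone diazide) | O=C1C=CC=C(Br)C1=[N+]=[N-] | intermediate
3 | 2,4-dibromophenol | Oc1ccc(Br)cc1Br | starting material
4 | 3-bromo-2-(2,4-dibromophenoxy)phenol | Oc1cccc(Br)c1Oc1ccc(Br)cc1Br | intermediate
5 | 3,4-dibromo-2-(2,4-dibromophenoxy)phenol (para-monobromide, not isolated) | Oc1ccc(Br)c(Br)c1Oc1ccc(Br)cc1Br | intermediate
6 | 3,4,6-tribromo-2-(2,4-dibromophenoxy)phenol (achiral) | Oc1c(Br)cc(Br)c(Br)c1Oc1ccc(Br)cc1Br | target

Total step count: 3. Longest linear sequence: 3 (1 → 2 → 4 → 6).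

**Steps most likely to fail**

**1. Step 2 (key O–H insertion).**
- Risks: slow carbenoid formation at a diazo carbon flanked by C=O and C–Br, Wolff ring contraction, C-arylation of 3, and a second insertion into the OH of 4.
- The fallback gives up carbene chemistry for the classical polar disconnection. It sets out from 3 and comes back at 4.
- Phenol 3 undergoes SNAr with commercial 3-bromo-2-fluorobenzaldehyde (K2CO3, DMAc, 130 °C; the ortho-CHO activates C–F). This gives 3-bromo-2-(2,4-dibromophenoxy)benzaldehyde F1.
- Baeyer–Villiger oxidation of the ortho-aryloxy aldehyde (mCPBA, CH2Cl2) gives 3-bromo-2-(2,4-dibromophenoxy)phenyl formate F2.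
- KOH in MeOH–H2O cleaves the formate to 4.

**2. Step 1 (neutral diazotisation).**
- Risks: triazene or azo coupling of 2 with unreacted electron-rich 1 in the weakly acidic medium, and loss of the light- and heat-sensitive 2 on concentration.
- The fallback replaces one-stage neutral nitrosation with a two-stage salt strategy built on a storable, purifiable precursor. It sets out from 1 and comes back at 2.
- Compound 1 is diazotised in strong acid (NaNO2, 48 % aq HBF4, 0 °C), where neither the amine nor the phenol can couple.
- The precipitated 2-bromo-6-hydroxybenzenediazonium tetrafluoroborate F3 is filtered and reprecipitated.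
- Compound 2 is released only just before use, by shaking F3 with cold aq NaHCO3/ClCH2CH2Cl. The dried organic layer is fed straight into step 2.

**3. Step 3 (late double bromination).**
- Risks: slow attack at C4 next to C3–Br, and overbromination at C6′ of ring B or at C5.
- The fallback reverses the order of events so that no bromination is done on the diaryl ether. It sets out from 1 and comes back at 6.
- Compound 1 is brominated as its fully N-protonated form (NBS 2.05 equiv, conc. H2SO4, 0 °C). OH (ortho/para), NH3+ (meta) and C3–Br (ortho/para) all direct to C4 and C6, giving 2-amino-3,4,6-tribromophenol F4.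
- Diazotisation (t-BuONO, cat. TFA, MeCN, 0 °C, dark) gives the more robust polyhalogenated 2,4,5-tribromo-6-diazocyclohexa-2,4-dien-1-one F5.
- Rh2(OAc)4-catalysed O–H insertion of F5 into 3 gives 6 directly.

**Further compounds**
F1 | step 2 | 3-bromo-2-(2,4-dibromophenoxy)benzaldehyde | O=Cc1cccc(Br)c1Oc1ccc(Br)cc1Br
F2 | step 2 | 3-bromo-2-(2,4-dibromophenoxy)phenyl formate | O=COc1cccc(Br)c1Oc1ccc(Br)cc1Br
F3 | step 1 | 2-bromo-6-hydroxybenzenediazonium tetrafluoroborate | Oc1cccc(Br)c1[N+]#N.F[B-](F)(F)F
F4 | step 3 | 2-amino-3,4,6-tribromophenol | Nc1c(O)c(Br)cc(Br)c1Br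
F5 | step 3 | 2,4,5-tribromo-6-diazocyclohexa-2,4-dien-1-one | O=C1C(Br)=CC(Br)=C(Br)C1=[N+]=[N-]
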